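Numbering used throughout: ring B = C1H2, C2(Br)=C3(CH3), C4H2, C5H2, spiro C6. Ring A = C6, C7(CH3)=C8H, C9H(OH), C10HBr, C11(CH3)2.
Enabling feature: in ring A the secondary bromide C10 sits next to the gem-dimethyl carbon C11, C11 is bonded to spiro C6, and C6 carries the C7=C8 alkene. The array Br–C10–C11–C6–C7(=C8) is the footprint of a C10/C11 bromiranium ion opened at its tertiary end by a C6=C7 alkene, followed by loss of H-8.
Cuts: C6–C11 (key step, which also turns C7=C8 back into an exocyclic E-C6=C7 alkene), the two C11–CH3 bonds (Grignard), C9–C10 (syn aldol of a bromoacetyl imide), C7–C8 (Stille), and C2–Br (from the carvone carbonyl).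
Forward: ring B is the carvone ring. The side chain is grown C7, then C8/C9, then C10/C11. Ring A is closed last, which creates both vicinal quaternary carbons, the spiro centre and the ring alkene at once.
Stereochemistry: C9 and C10 come from the (R)-4-benzyloxazolidinone aldol. C6 is relayed from C10 through a chair transition state, and this relay is stereospecific because C6=C7 is E. That geometry comes from 1,4-reduction of an s-trans dienone.
Key step: step 15

Remark: the carvone stereocentre is erased in step 4, so either enantiomer serves and the (R)-form is drawn. Carvone C1(=O) becomes C2, C2(CH3) becomes C3, C6H2 becomes C1, C5 becomes C6, and the isopropenyl carbon becomes C7.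

Step 1
Reactants: 1 (R)-(−)-carvone
Product: 3 (5R)-2-methyl-5-(prop-1-en-2-yl)cyclohex-1-en-1-yl trifluoromethanesulfonate, via lithium enolate 2 (not isolated)
Conditions: L-Selectride (1.05 equiv), THF, −78 °C; then PhNTf2, −78 °C → rt
Reagents that add atoms: N-phenylbis(trifluoromethanesulfonimide) O=S(=O)(N(c1ccccc1)S(=O)(=O)C(F)(F)F)C(F)(F)F
Why: Conjugate reduction with enolate trapping: the hindered borohydride adds 1,4 to the β-unsubstituted enone, so the enolate and then the triflate hold the tetrasubstituted C2=C3 double bond exactly where the vinyl bromide of ring B must sit, and no stereocentre is made or touched.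

Step 2
Reactants: 3 enol triflate
Product: 4 (4R)-2-bromo-1-methyl-4-(prop-1-en-2-yl)cyclohex-1-ene
Conditions: LiBr (1.5 equiv), [Cp*Ru(MeCN)3]OTf (5 mol %), DMI, 60 °C
Reagents that add atoms: lithium bromide [Li+].[Br-]
Why: Ruthenium-catalysed triflate–halide exchange of alkenyl triflates replaces C2–OTf by C2–Br with the double bond held in place, and the isopropenyl group is a spectator.

Step 3
Reactants: 4 vinyl bromide
Product: 6 1-[(1R)-3-bromo-4-methylcyclohex-3-en-1-yl]ethan-1-one, via vicinal diol 5 (not isolated)
Conditions: K2OsO4·2H2O (2 mol %), NaIO4 (4 equiv), 2,6-lutidine, dioxane–H2O, rt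
Reagents that add atoms: sodium periodate [Na+].[O-]I(=O)(=O)=O
Why: Lemieux–Johnson cleavage: osmium tetroxide attacks the unhindered 1,1-disubstituted alkene far faster than the tetrasubstituted, bromine-deactivated ring alkene, and periodate cleaves the diol to the C7 methyl ketone.

Step 4
Reactants: 6 methyl ketone
Product: 8 1-(3-bromo-4-methylcyclohexa-1,3-dien-1-yl)ethan-1-one, via silyl enol ether 7 (not isolated)
Conditions: TMSCl, NaI, Et3N, MeCN, rt; crude 7, then Pd(OAc)2 (1.05 equiv), MeCN, rt
Reagents that add atoms: none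
Why: Thermodynamic silylation followed by Saegusa–Ito oxidation: only the C6=C7 silyl enol ether has β-hydrogens, so the methyl-side isomer cannot dehydrogenate, and β-hydride elimination should take the weaker allylic C1–H to give the fully conjugated C1=C6/C2=C3 dienone, with any C5=C6 isomer removed by chromatography.

Step 5
Reactants: 8 dienone
Product: 10 (1E)-1-(3-bromo-4-methylcyclohex-3-en-1-ylidene)ethyl trifluoromethanesulfonate, via lithium enolate 9 (not isolated)
Conditions: L-Selectride (1.05 equiv), THF, −78 °C; then N-(5-chloropyridin-2-yl)triflimide, −78 → 0 °C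
Reagents that add atoms: N-(5-chloropyridin-2-yl)bis(trifluoromethanesulfonimide) O=S(=O)(N(c1ccc(Cl)cn1)S(=O)(=O)C(F)(F)F)C(F)(F)F
Why: Conjugate reduction with enolate trapping, in which enone conformation becomes enolate geometry: the acetyl group sits s-trans (C7=O anti to C1=C6, CH3 next to H-1 rather than C5H2), so hydride delivery to C1 (C3 is fully substituted and closed to 1,6-attack) gives the tetrasubstituted enolate with O syn to C5 and CH3 syn to C1, and O-triflation freezes this geometry.

Step 6
Reactants: 10 (E)-enol triflate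
Product: 11 (4E)-2-bromo-4-(but-3-en-2-ylidene)-1-methylcyclohex-1-ene
Conditions: Bu3SnCH=CH2, Pd(PPh3)4 (5 mol %), LiCl (3 equiv), DMF, rt → 40 °C
Reagents that add atoms: tributyl(vinyl)stannane C=C[Sn](CCCC)(CCCC)CCCC
Why: Stille coupling with retention at C7: oxidative addition of Pd(0) to an alkenyl triflate in DMF/LiCl is much faster than to the hindered tetrasubstituted alkenyl bromide at C2, so only C7–O is exchanged for the vinyl group (C8=C9), which stays syn to C5.

Step 7
Reactants: 11 triene
Product: 13 (3E)-3-(3-bromo-4-methylcyclohex-3-en-1-ylidene)butan-1-ol, via alkylborane 12 (not isolated)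
Conditions: 9-BBN-H (1.1 equiv), THF, 0 °C → rt; then NaOH, 30 % H2O2, 0 °C
Reagents that add atoms: hydrogen peroxide OO
Why: Anti-Markovnikov hydroboration–oxidation: 9-BBN adds only to the monosubstituted alkene with boron on C9, both tetrasubstituted alkenes are inert, and the E geometry is untouched.

Step 8
Reactants: 13 homoallylic alcohol
Product: 14 (3E)-3-(3-bromo-4-methylcyclohex-3-en-1-ylidene)butanal
Conditions: Dess–Martin periodinane, NaHCO3, CH2Cl2, 0 °C; used at once
Reagents that add atoms: none
Why: Buffered Dess–Martin oxidation is mild enough to give the β,γ-unsaturated aldehyde without moving C6=C7 into conjugation.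

Step 9
Reactants: 15 (R)-4-benzyl-1,3-oxazolidin-2-one; 16 bromoacetyl bromide
Product: 18 (4R)-4-benzyl-3-(bromoacetyl)-1,3-oxazolidin-2-one, via lithium oxazolidinide 17 (not isolated)
Conditions: n-BuLi, THF, −78 °C; then 16, −78 → 0 °C
Reagents that add atoms: none
Why: N-acylation of the lithiated auxiliary occurs at the acyl bromide much faster than substitution at the CH2Br carbon.

Step 10
Reactants: 18 bromoacetyl imide; 14 aldehyde
Product: 21 (4R)-4-benzyl-3-[(2R,3S,5E)-2-bromo-5-(3-bromo-4-methylcyclohex-3-en-1-ylidene)-3-hydroxyhexanoyl]-1,3-oxazolidin-2-one, via boron enolate 19 (not isolated), via boron aldolate 20 (not isolated)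
Conditions: 18, Bu2BOTf, Et3N, CH2Cl2, −78 → 0 °C; 14, −78 → 0 °C; then pH 7 buffer, MeOH, 30 % H2O2, 0 °C
Reagents that add atoms: none
Why: Evans syn aldol: the Z-boron enolate reacts through a closed chair on the face away from the benzyl group, which sets C10 and C9 together as the syn bromohydrin, the relationship that becomes trans-diequatorial O/Br in ring A.

Step 11
Reactants: 21 aldol adduct
Product: 22 methyl (2R,3S,5E)-2-bromo-5-(3-bromo-4-methylcyclohex-3-en-1-ylidene)-3-hydroxyhexanoate
Conditions: Sm(OTf)3 (10 mol %), MeOH, rt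
Reagents that add atoms: methanol CO
Why: Lanthanide-triflate-catalysed methanolysis of the N-acyloxazolidinone is non-basic, so epoxide closure of the bromohydrin, epimerisation at C10 and retro-aldol cleavage are avoided.

Step 12
Reactants: 22 hydroxy ester
Product: 23 methyl (2R,3S,5E)-2-bromo-5-(3-bromo-4-methylcyclohex-3-en-1-ylidene)-3-[(tert-butyldimethylsilyl)oxy]hexanoate
Conditions: TBSOTf, 2,6-lutidine, CH2Cl2, −78 → 0 °C
Reagents that add atoms: tert-butyldimethylsilyl trifluoromethanesulfonate CC(C)(C)[Si](C)(C)OS(=O)(=O)C(F)(F)F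
Why: Silylation masks the C9 oxygen as a non-participating ether, so that it can neither displace the bromide under the Grignard conditions nor trap the bromiranium ion later.

Step 13
Reactants: 23 silyloxy ester
Product: 26 (3R,4S,6E)-3-bromo-6-(3-bromo-4-methylcyclohex-3-en-1-ylidene)-4-[(tert-butyldimethylsilyl)oxy]-2-methylheptan-2-ol, via methyl ketone 24 (not isolated), via magnesium alkoxide 25 (not isolated)
Conditions: MeMgBr (3 equiv), LaCl3·2LiCl (30 mol %), THF, −78 → −30 °C; sat. NH4Cl at −30 °C
Reagents that add atoms: methylmagnesium bromide C[Mg]Br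
Why: Double Grignard addition to the ester builds C11 with its gem-dimethyl group, the lanthanum salt suppresses enolisation and loss of silanolate, the flanked C10–Br is closed to SN2, and the cold quench prevents closure of the halohydrin alkoxide to an epoxide.

Step 14
Reactants: 26 tertiary alcohol
Product: 27 tert-butyl{[(3R,4S,6E)-3-bromo-6-(3-bromo-4-methylcyclohex-3-en-1-ylidene)-2-chloro-2-methylheptan-4-yl]oxy}dimethylsilane
Conditions: 1-chloro-N,N,2-trimethylprop-1-en-1-amine (1.5 equiv), CH2Cl2, 0 °C → rt
Reagents that add atoms: 1-chloro-N,N,2-trimethylprop-1-en-1-amine CC(C)=C(Cl)N(C)C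
Why: Neutral chlorodehydroxylation of a tertiary alcohol with an α-chloroenamine: in non-ionising CH2Cl2 the alkoxy-iminium chloride ion pair collapses at the tertiary carbon faster than the alkene can intervene, C10 is not disturbed, and no free acid arises that could scramble the C6=C7 geometry or cleave the silyl ether.

Step 15
Reactants: 27 vicinal bromochloride
Product: 30 tert-butyl{[(3S,4S,6S)-4,8-dibromo-1,5,5,9-tetramethylspiro[5.5]undeca-1,8-dien-3-yl]oxy}dimethylsilane, via bromiranium ion 28 (not isolated), via C7 cation 29 (not isolated)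
Conditions: (CF3)2CHOH (0.01 M), 2,6-di-tert-butyl-4-methylpyridine (1.5 equiv), 25 → 40 °C
Reagents that add atoms: none
Why: In the strongly ionising, non-nucleophilic solvent the tertiary C11–Cl bond heterolyses with help from the anti C10 bromine to give bromiranium ion 28 with no external Br+ present (so the electron-rich C6=C7 alkene never meets an electrophilic bromine source), C6 opens 28 at its tertiary carbon C11 anti to bromine to give the tertiary C7 cation 29, and 29 loses H-8 to the hindered base. The closest known reaction type is the bromonium-initiated cation–olefin (polyene) cyclisation in its enantiospecific form started by solvolysis of a vicinal bromochloride, and the event copies the biogenetic γ-bisabolene to chamigrene ring closure. Ring A closes 6-endo at both partners, since C6 and C7 of the alkene and C10 and C11 of the bromiranium all end inside the ring, through a chair. C10 keeps its configuration because only the C11–Br bond breaks, the anti opening places Br equatorial, and the syn-related C9 silyl ether is then also equatorial, which is the trans O/Br pair of the target. C6 is fixed by this chair together with the E geometry: C5, the alkene substituent cis to C8, becomes axial on the face of the C9 oxygen, and C1 becomes equatorial on the face of the bromine, which is the (6S) spiro centre. The step needs capture by C6 rather than 5-exo capture by C7 (both give tertiary cations, and the chair overlap typical of 1,5-diene cyclisations favours the six-membered ring), an inert C2=C3 alkene (deactivated by its bromine and out of reach), and loss of H-8 rather than a methyl proton (an axial C8–H is aligned with the empty orbital and leads to the more substituted alkene).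

Step 16
Reactants: 30 silyl ether
Product: 31 (3S,4S,6S)-4,8-dibromo-1,5,5,9-tetramethylspiro[5.5]undeca-1,8-dien-3-ol (target)
Conditions: HF·pyridine, pyridine, THF, 0 °C → rt
Reagents that add atoms: none
Why: Fluoride desilylation under weakly acidic conditions avoids a free alkoxide next to C10–Br (no epoxide closure), does not ionise the allylic alcohol, and touches none of the three stereocentres.

Compound list
1 | (R)-(−)-carvone | CC1=CC[C@H](CC1=O)C(C)=C | starting material
2 | lithium (5R)-2-methyl-5-(prop-1-en-2-yl)cyclohex-1-en-1-olate | CC1=C([O-])C[C@@H](CC1)C(C)=C.[Li+] | intermediate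
3 | (5R)-2-methyl-5-(prop-1-en-2-yl)cyclohex-1-en-1-yl trifluoromethanesulfonate | CC1=C(OS(=O)(=O)C(F)(F)F)C[C@@H](CC1)C(C)=C | intermediate
4 | (4R)-2-bromo-1-methyl-4-(prop-1-en-2-yl)cyclohex-1-ene | CC1=C(Br)C[C@@H](CC1)C(C)=C | intermediate
5 | 2-[(1R)-3-bromo-4-methylcyclohex-3-en-1-yl]propane-1,2-diol (both epimers at the carbinol carbon) | CC1=C(Br)C[C@@H](CC1)C(C)(O)CO | intermediate
6 | 1-[(1R)-3-bromo-4-methylcyclohex-3-en-1-yl]ethan-1-one | CC1=C(Br)C[C@@H](CC1)C(C)=O | intermediate
7 | [1-(3-bromo-4-methylcyclohex-3-en-1-ylidene)ethoxy]trimethylsilane (E/Z mixture) | CC(O[Si](C)(C)C)=C1CCC(C)=C(Br)C1 | intermediate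
8 | 1-(3-bromo-4-methylcyclohexa-1,3-dien-1-yl)ethan-1-one | CC(=O)C1=CC(Br)=C(C)CC1 | intermediate
9 | lithium (1E)-1-(3-bromo-4-methylcyclohex-3-en-1-ylidene)ethan-1-olate (O syn to C5) | C/C([O-])=C1/CCC(C)=C(Br)C1.[Li+] | intermediate
10 | (1E)-1-(3-bromo-4-methylcyclohex-3-en-1-ylidene)ethyl trifluoromethanesulfonate | C/C(OS(=O)(=O)C(F)(F)F)=C1/CCC(C)=C(Br)C1 | intermediate
11 | (4E)-2-bromo-4-(but-3-en-2-ylidene)-1-methylcyclohex-1-ene | C/C(C=C)=C1/CCC(C)=C(Br)C1 | intermediate
12 | 9-[(3E)-3-(3-bromo-4-methylcyclohex-3-en-1-ylidene)butyl]-9-borabicyclo[3.3.1]nonane | C/C(CCB2C3CCCC2CCC3)=C1/CCC(C)=C(Br)C1 | intermediate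
13 | (3E)-3-(3-bromo-4-methylcyclohex-3-en-1-ylidene)butan-1-ol | C/C(CCO)=C1/CCC(C)=C(Br)C1 | intermediate
14 | (3E)-3-(3-bromo-4-methylcyclohex-3-en-1-ylidene)butanal | C/C(CC=O)=C1/CCC(C)=C(Br)C1 | intermediate
15 | (R)-4-benzyl-1,3-oxazolidin-2-one | O=C1N[C@H](Cc2ccccc2)CO1 | starting material
16 | bromoacetyl bromide | BrCC(Br)=O | starting material
17 | lithium salt of (R)-4-benzyl-1,3-oxazolidin-2-one | O=C1[N-][C@H](Cc2ccccc2)CO1.[Li+] | intermediate
18 | (4R)-4-benzyl-3-(bromoacetyl)-1,3-oxazolidin-2-one | O=C(CBr)N1[C@H](Cc2ccccc2)COC1=O | intermediate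
19 | (Z)-dibutylboron enolate of 18 | Br/C=C(\OB(CCCC)CCCC)N1[C@H](Cc2ccccc2)COC1=O | intermediate
20 | dibutylboron aldolate of 21 | C/C(C[C@H](OB(CCCC)CCCC)[C@@H](Br)C(=O)N2[C@H](Cc3ccccc3)COC2=O)=C1/CCC(C)=C(Br)C1 | intermediate
21 | (4R)-4-benzyl-3-[(2R,3S,5E)-2-bromo-5-(3-bromo-4-methylcyclohex-3-en-1-ylidene)-3-hydroxyhexanoyl]-1,3-oxazolidin-2-one | C/C(C[C@H](O)[C@@H](Br)C(=O)N2[C@H](Cc3ccccc3)COC2=O)=C1/CCC(C)=C(Br)C1 | intermediate
22 | methyl (2R,3S,5E)-2-bromo-5-(3-bromo-4-methylcyclohex-3-en-1-ylidene)-3-hydroxyhexanoate | C/C(C[C@H](O)[C@@H](Br)C(=O)OC)=C1/CCC(C)=C(Br)C1 | intermediate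
23 | methyl (2R,3S,5E)-2-bromo-5-(3-bromo-4-methylcyclohex-3-en-1-ylidene)-3-[(tert-butyldimethylsilyl)oxy]hexanoate | C/C(C[C@H](O[Si](C)(C)C(C)(C)C)[C@@H](Br)C(=O)OC)=C1/CCC(C)=C(Br)C1 | intermediate
24 | (3R,4S,6E)-3-bromo-6-(3-bromo-4-methylcyclohex-3-en-1-ylidene)-4-[(tert-butyldimethylsilyl)oxy]heptan-2-one | C/C(C[C@H](O[Si](C)(C)C(C)(C)C)[C@@H](Br)C(C)=O)=C1/CCC(C)=C(Br)C1 | intermediate
25 | bromomagnesium alkoxide of 26 | C/C(C[C@H](O[Si](C)(C)C(C)(C)C)[C@@H](Br)C(C)(C)O[Mg]Br)=C1/CCC(C)=C(Br)C1 | intermediate
26 | (3R,4S,6E)-3-bromo-6-(3-bromo-4-methylcyclohex-3-en-1-ylidene)-4-[(tert-butyldimethylsilyl)oxy]-2-methylheptan-2-ol | C/C(C[C@H](O[Si](C)(C)C(C)(C)C)[C@@H](Br)C(C)(C)O)=C1/CCC(C)=C(Br)C1 | intermediate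
27 | tert-butyl{[(3R,4S,6E)-3-bromo-6-(3-bromo-4-methylcyclohex-3-en-1-ylidene)-2-chloro-2-methylheptan-4-yl]oxy}dimethylsilane | C/C(C[C@H](O[Si](C)(C)C(C)(C)C)[C@@H](Br)C(C)(C)Cl)=C1/CCC(C)=C(Br)C1 | intermediate
28 | C10/C11 bromiranium ion from 27 (chloride ion pair) | C/C(C[C@H](O[Si](C)(C)C(C)(C)C)[C@H]2[Br+]C2(C)C)=C1/CCC(C)=C(Br)C1.[Cl-] | intermediate
29 | spirocyclic tertiary C7 cation (chloride ion pair) | C[C+]1C[C@H](O[Si](C)(C)C(C)(C)C)[C@@H](Br)C(C)(C)[C@]12CCC(C)=C(Br)C2.[Cl-] | intermediate
30 | tert-butyl{[(3S,4S,6S)-4,8-dibromo-1,5,5,9-tetramethylspiro[5.5]undeca-1,8-dien-3-yl]oxy}dimethylsilane | CC1=C[C@H](O[Si](C)(C)C(C)(C)C)[C@@H](Br)C(C)(C)[C@]12CCC(C)=C(Br)C2 | intermediate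
31 | (3S,4S,6S)-4,8-dibromo-1,5,5,9-tetramethylspiro[5.5]undeca-1,8-dien-3-ol | CC1=C[C@H](O)[C@@H](Br)C(C)(C)[C@]12CCC(C)=C(Br)C2 | target

Total steps: 16. Longest linear sequence: 15 (steps 1–8 and 10–16; step 9 is a side branch).

Steps most likely to fail

Step 15. Cation 29 may lose a proton from the C7 methyl group instead of from C8, which would place the alkene outside the ring. Slow ionisation of the inductively deactivated chloride would give this pathway more time. Fallback: ring closure and alkene placement are separated. Setting out from 27, the ionisation is run as before, and the exocyclic 7-methylidene silyl ether F1 is kept rather than discarded. A separate cobalt-hydride hydrogen-atom-transfer isomerisation (Co(salen) chloride cat., PhSiH3 cat., benzene, rt) then moves the 1,1-disubstituted alkene into the more substituted ring position. The conditions are neutral and radical, so the silyl ether, the secondary bromide and the tetrasubstituted vinyl bromide should be left alone. The route is rejoined at 30.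

Step 5. The hydride may add 1,2 to the ketone, or the reaction may run through the minor s-cis rotamer with loss of geometric purity. Fallback: the stereospecific reduction is replaced by direct enol triflation and separation. Setting out from ketone 6, Tf2O and 2,6-di-tert-butyl-4-methylpyridine in CH2Cl2 should give the more substituted enol triflates, namely 10 together with the (1Z)-enol triflate F2. The two are separated by chromatography on silver-nitrate-impregnated silica. The route is rejoined at 10, and steps 4 and 5 are bypassed.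

Step 4. Silylation may occur toward the methyl group, β-hydride loss may occur toward C5, or the cyclohexadiene may be oxidised further to the arene. Fallback: the palladium-mediated dehydrogenation is replaced by a selenoxide syn-elimination, which needs no silyl enol ether and no oxidising metal. Setting out from 6, PhSeCl in EtOAc should selenenylate through the more substituted enol to give the α-(phenylselanyl) ketone F3. H2O2/pyridine in CH2Cl2 at 0 °C then gives the selenoxide F4, which eliminates at or below room temperature, preferably toward the allylic C1–H. The route is rejoined at 8.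

Further compounds
F1 | step 15 | tert-butyl{[(3S,4S,6S)-4,8-dibromo-5,5,9-trimethyl-1-methylidenespiro[5.5]undec-8-en-3-yl]oxy}dimethylsilane | C=C1C[C@H](O[Si](C)(C)C(C)(C)C)[C@@H](Br)C(C)(C)[C@]12CCC(C)=C(Br)C2
F2 | step 5 | (1Z)-1-(3-bromo-4-methylcyclohex-3-en-1-ylidene)ethyl trifluoromethanesulfonate | C/C(OS(=O)(=O)C(F)(F)F)=C1\CCC(C)=C(Br)C1
F3 | step 4 | 1-[3-bromo-4-methyl-1-(phenylselanyl)cyclohex-3-en-1-yl]ethan-1-one (racemic) | CC(=O)C1([Se]c2ccccc2)CCC(C)=C(Br)C1
F4 | step 4 | 1-[3-bromo-4-methyl-1-(phenylseleninyl)cyclohex-3-en-1-yl]ethan-1-one | CC(=O)C1([Se](=O)c2ccccc2)CCC(C)=C(Br)C1
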